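**Retrosynthetic overview**
The C18 carboxyl is taken back to a CH2O–silyl group and C3–H to a temporary 3β-hydroxyl; both come from one (2S,3S)-epoxide terminus, and the route removes the C3 oxygen again by radical deoxygenation.
Key disconnection: C4–C5 (closes ring A) together with C9–C10 (closes ring B) in one Lewis acid-promoted, epoxide-initiated, allylsilane-terminated cation–olefin bicyclisation of an acyclic epoxy triene; ring A forms first, ring B second, and loss of silicon from C17 leaves the C8=C17 alkene.
Enabling feature: the head-to-tail 1,5-diene lineage of the trans-fused rings A and B, i.e. the array C4/C5=C10/C9=C8 in which quaternary C4 and C10 are each bonded to a ring CH (C5, C9); the C8(17) methylene marks where a silyl group can depart, and the equatorial C18 carboxyl matches the (E)-substituent of the epoxide carbon.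
Acyclic precursor: C9–C11 bond by Negishi sp2–sp3 coupling of a (Z)-2-(silylmethyl)alkenyl iodide (syn-carbocupration of a geranyl-derived 1,5-enyne) with a homoallylic zinc reagent that already carries the (E)-allylic acetate; then Sharpless epoxidation.
Starting materials: geranyl chloride, 1-(trimethylsilyl)propyne and the tert-butyldimethylsilyl ether of but-3-yn-1-ol.

Key step: step 13

Remark: labdane numbering is used for the bicyclic compounds and for the corresponding carbons of the acyclic precursors (C17 = methylene carbon on C8; C18 = equatorial, α carbon on C4, trans to the C10 methyl; C19 = axial 4β-methyl), and the three starting materials are taken to be commercial.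

**Route**

Step 1
Reactants: 1 geranyl chloride, (2E)-1-chloro-3,7-dimethylocta-2,6-diene
Product: 2 (2E,6E)-8-chloro-2,6-dimethylocta-2,6-dien-1-ol
Conditions: SeO2 (cat.), t-BuOOH, salicylic acid (cat.), CH2Cl2, 0 °C to rt
Reagents that add atoms: tert-butyl hydroperoxide, CC(C)(C)OO (terminal oxidant; the oxygen is relayed by selenium dioxide, O=[Se]=O)
Why: Allylic oxidation with catalytic SeO2 (ene reaction then [2,3]-sigmatropic shift) should hydroxylate the (E)-methyl group of the electron-rich terminal alkene selectively, because the other alkene is deactivated by the allylic chloride, which places the future C18 oxygen trans to the chain.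

Step 2
Reactants: 2 (2E,6E)-8-chloro-2,6-dimethylocta-2,6-dien-1-ol
Product: 3 tert-butyl{[(2E,6E)-8-chloro-2,6-dimethylocta-2,6-dien-1-yl]oxy}dimethylsilane
Conditions: TBSOTf, 2,6-lutidine, CH2Cl2, −78 °C
Reagents that add atoms: tert-butyldimethylsilyl trifluoromethanesulfonate, CC(C)(C)[Si](C)(C)OS(=O)(=O)C(F)(F)F
Why: Silyl ether formation with the triflate and a hindered, non-nucleophilic base should protect the primary alcohol for the organometallic steps without displacing the allylic chloride.

Step 3
Reactants: 3 tert-butyl{[(2E,6E)-8-chloro-2,6-dimethylocta-2,6-dien-1-yl]oxy}dimethylsilane; 4 silylpropyne 1-(trimethylsilyl)prop-1-yne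
Product: 7 tert-butyl{[(2E,6E)-2,6-dimethylundeca-2,6-dien-10-yn-1-yl]oxy}dimethylsilane, via lithiated silylpropyne 5 (not isolated), via silylalkyne 6 (not isolated)
Conditions: 4, n-BuLi, THF, −78 °C; then 3, −78 °C to rt; then K2CO3, MeOH, rt
Reagents that add atoms: n-butyllithium, [Li]CCCC (lithium retained only in intermediate 5)
Why: Propargylic lithiation of the silylpropyne and SN2 alkylation at the primary allylic chloride (the silyl group blocks the allenyl terminus and the (E)-alkene is retained) should give the silylated 1,5-enyne, and potassium carbonate in methanol then removes the alkynyl silyl group while the silyl ether survives.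

Step 4
Reactants: 7 tert-butyl{[(2E,6E)-2,6-dimethylundeca-2,6-dien-10-yn-1-yl]oxy}dimethylsilane
Product: 9 tert-butyl{[(2E,6E,10Z)-11-iodo-2,6-dimethyl-10-[(trimethylsilyl)methyl]undeca-2,6,10-trien-1-yl]oxy}dimethylsilane, via alkenylcopper 8 (not isolated)
Conditions: Me3SiCH2MgCl, CuBr·SMe2, Et2O–Me2S, −35 °C to rt; then I2, THF, −35 °C
Reagents that add atoms: (trimethylsilyl)methylmagnesium chloride, C[Si](C)(C)C[Mg]Cl; iodine, II; copper bromide–dimethyl sulfide complex, [Cu]Br.CSC (copper retained only in intermediate 8)
Why: syn-Carbocupration of a terminal alkyne by an alkylcopper–magnesium halide reagent should place the silylmethyl group on the internal carbon (future C8) and copper on the terminal carbon (future C9) on the same side, and iodinolysis with retention then fixes the geometry in which C7 is trans to iodine, which is the geometry needed for an equatorial side chain at C9.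

Step 5
Reactants: 10 tert-butyl(but-3-yn-1-yloxy)dimethylsilane
Product: 12 (2E)-5-[(tert-butyldimethylsilyl)oxy]-3-methylpent-2-en-1-ol, via alkenylalane 11 (not isolated)
Conditions: Me3Al, Cp2ZrCl2 (cat.), CH2Cl2, 0 °C to rt; then n-BuLi, (CH2O)n, THF, −78 °C to rt
Reagents that add atoms: trimethylaluminium, C[Al](C)C; formaldehyde (from paraformaldehyde), C=O
Why: Zirconium-catalysed carboalumination (Negishi) should add methyl and aluminium syn across the alkyne with methyl on the internal carbon, and hydroxymethylation of the derived alanate with formaldehyde proceeds with retention, so the (E)-trisubstituted alkene of the side chain (C13=C14) is set here.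

Step 6
Reactants: 12 (2E)-5-[(tert-butyldimethylsilyl)oxy]-3-methylpent-2-en-1-ol
Product: 13 (2E)-5-[(tert-butyldimethylsilyl)oxy]-3-methylpent-2-en-1-yl acetate
Conditions: Ac2O, pyridine, DMAP (cat.), CH2Cl2, 0 °C to rt
Reagents that add atoms: acetic anhydride, CC(=O)OC(C)=O
Why: DMAP-catalysed acetylation of the primary allylic alcohol should install the C15 acetate of the target at the start, where it is the only free hydroxyl.

Step 7
Reactants: 13 (2E)-5-[(tert-butyldimethylsilyl)oxy]-3-methylpent-2-en-1-yl acetate
Product: 14 (2E)-5-hydroxy-3-methylpent-2-en-1-yl acetate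
Conditions: HF·pyridine, pyridine, THF, 0 °C to rt
Reagents that add atoms: none
Why: Fluoride-induced cleavage of the primary silyl ether under buffered conditions should free the homoallylic alcohol and leave the acetate untouched.

Step 8
Reactants: 14 (2E)-5-hydroxy-3-methylpent-2-en-1-yl acetate
Product: 15 (2E)-5-iodo-3-methylpent-2-en-1-yl acetate
Conditions: I2, PPh3, imidazole, CH2Cl2, 0 °C
Reagents that add atoms: iodine, II
Why: Appel-type iodination should convert the primary alcohol to the iodide by SN2 displacement of the oxyphosphonium ion without affecting the allylic acetate.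

Step 9
Reactants: 15 (2E)-5-iodo-3-methylpent-2-en-1-yl acetate; 9 tert-butyl{[(2E,6E,10Z)-11-iodo-2,6-dimethyl-10-[(trimethylsilyl)methyl]undeca-2,6,10-trien-1-yl]oxy}dimethylsilane
Product: 17 (2E,6Z,10E,14E)-16-[(tert-butyldimethylsilyl)oxy]-3,11,15-trimethyl-7-[(trimethylsilyl)methyl]hexadeca-2,6,10,14-tetraen-1-yl acetate, via alkylzinc iodide 16 (not isolated)
Conditions: 15, Zn dust, LiCl, THF, rt; then 9, PdCl2(dppf) (cat.), THF, rt
Reagents that add atoms: zinc, [Zn] (retained only in intermediate 16)
Why: LiCl-assisted insertion of zinc into the primary C–I bond should give an ester-tolerant alkylzinc iodide, and Negishi sp3–sp2 cross-coupling forms the C9–C11 bond with retention of the alkenyl iodide geometry, oxidative addition of zerovalent palladium to the C–I bond being much faster than ionisation of the primary allylic acetate at room temperature.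

Step 10
Reactants: 17 (2E,6Z,10E,14E)-16-[(tert-butyldimethylsilyl)oxy]-3,11,15-trimethyl-7-[(trimethylsilyl)methyl]hexadeca-2,6,10,14-tetraen-1-yl acetate
Product: 18 (2E,6Z,10E,14E)-16-hydroxy-3,11,15-trimethyl-7-[(trimethylsilyl)methyl]hexadeca-2,6,10,14-tetraen-1-yl acetate
Conditions: PPTS, MeOH, rt
Reagents that add atoms: none
Why: Mild acid-catalysed methanolysis should remove the primary tert-butyldimethylsilyl ether while the acetate and the acid-sensitive allylsilane stay intact (fluoride is avoided because it would activate the allylsilane).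

Step 11
Reactants: 18 (2E,6Z,10E,14E)-16-hydroxy-3,11,15-trimethyl-7-[(trimethylsilyl)methyl]hexadeca-2,6,10,14-tetraen-1-yl acetate
Product: 19 (2E,6Z,10E)-13-[(2S,3S)-3-(hydroxymethyl)-3-methyloxiran-2-yl]-3,11-dimethyl-7-[(trimethylsilyl)methyl]trideca-2,6,10-trien-1-yl acetate
Conditions: Ti(OiPr)4 (cat.), L-(+)-diethyl tartrate, t-BuOOH, 4 Å MS, CH2Cl2, −20 °C
Reagents that add atoms: tert-butyl hydroperoxide, CC(C)(C)OO
Why: Sharpless asymmetric epoxidation is directed by the allylic hydroxyl and so should touch only the C3=C4 alkene among four trisubstituted alkenes, and with L-(+)-diethyl tartrate oxygen is delivered to the face of the (E)-2-methyl allylic alcohol that gives the (2S,3S)-epoxide, which sets C3 and C4 of the substrate under reagent control.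

Step 12
Reactants: 19 (2E,6Z,10E)-13-[(2S,3S)-3-(hydroxymethyl)-3-methyloxiran-2-yl]-3,11-dimethyl-7-[(trimethylsilyl)methyl]trideca-2,6,10-trien-1-yl acetate
Product: 20 (2E,6Z,10E)-13-[(2S,3S)-3-{[(tert-butyldiphenylsilyl)oxy]methyl}-3-methyloxiran-2-yl]-3,11-dimethyl-7-[(trimethylsilyl)methyl]trideca-2,6,10-trien-1-yl acetate
Conditions: TBDPSCl, imidazole, DMAP (cat.), CH2Cl2, rt
Reagents that add atoms: tert-butyl(chloro)diphenylsilane, CC(C)(C)[Si](Cl)(c1ccccc1)c1ccccc1
Why: Silylation of the primary hydroxyl with the bulky tert-butyldiphenylsilyl group should give a non-chelating, non-participating ether that withstands MeAlCl2, so that the C18 oxygen cannot direct or intercept the epoxide opening.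

Step 13
Reactants: 20 (2E,6Z,10E)-13-[(2S,3S)-3-{[(tert-butyldiphenylsilyl)oxy]methyl}-3-methyloxiran-2-yl]-3,11-dimethyl-7-[(trimethylsilyl)methyl]trideca-2,6,10-trien-1-yl acetate
Product: 21 labdane alcohol 18-[(tert-butyldiphenylsilyl)oxy]-3β-hydroxylabda-8(17),13E-dien-15-yl acetate (4α-CH2OSi; 4β-CH3; 5α-H; 9α-H; 10β-CH3)
Conditions: MeAlCl2 (2.5 equiv), CH2Cl2, −78 °C; aqueous NaHCO3–Rochelle salt work-up
Reagents that add atoms: none
Why: MeAlCl2 coordinates the epoxide oxygen, the C5=C10 π bond attacks the tertiary epoxide carbon C4 anti to the breaking C4–O bond, the developing C10 cation is captured at C9 by the allylsilane, and loss of the trimethylsilyl group from C17 forms the C8=C17 alkene and ends the cascade at the bicycle. The closest known reaction type is the Lewis acid-promoted, epoxide-initiated and allylsilane-terminated cation–olefin polycyclisation of epoxy polyenes, including substrates whose epoxide carbon carries an alkoxymethyl group. Ring A closes by 6-endo-trig attack of the C5=C10 alkene (exo-tet opening at C4 of the epoxide) and ring B by 6-endo-trig attack of the C8=C9 allylsilane on C10, through a chair–chair fold. C4 is set by stereospecific inversion at the (S)-epoxide carbon, so the (E)-CH2OSi group becomes the equatorial 4α substituent (C18) and the methyl the axial 4β one; C5 and C10 are set trans by antiperiplanar addition across the (E)-C5=C10 alkene; C9 is set by the allylsilane geometry (C11 trans to C7 gives the equatorial 9β side chain); and the absolute sense of the fold is fixed by the C3 stereocentre, whose oxygen sits equatorial in the chair and ends as the 3β-hydroxyl. The step needs cleavage of the tertiary C4–O bond rather than C3–O, a single mode of termination and survival of the acetate: the tertiary, π-assisted position and the six-membered transition state should secure the first, the β-silicon effect should give only the 8(17)-alkene and no third ring, and the C13=C14 alkene is electron-poor and out of reach while the acetate is only a spectator Lewis base at −78 °C (hence the excess of MeAlCl2, which also scavenges adventitious protons).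

Step 14
Reactants: 21 labdane alcohol 18-[(tert-butyldiphenylsilyl)oxy]-3β-hydroxylabda-8(17),13E-dien-15-yl acetate
Product: 22 thiocarbonyl derivative 18-[(tert-butyldiphenylsilyl)oxy]-3β-[(1H-imidazol-1-ylcarbonothioyl)oxy]labda-8(17),13E-dien-15-yl acetate
Conditions: 1,1'-thiocarbonyldiimidazole, DMAP, ClCH2CH2Cl, 80 °C
Reagents that add atoms: 1,1'-thiocarbonyldiimidazole, S=C(n1ccnc1)n1ccnc1
Why: Acylation of the equatorial C3 hydroxyl, the only free hydroxyl, with 1,1'-thiocarbonyldiimidazole should give the thiocarbonyl derivative required for Barton–McCombie deoxygenation.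

Step 15
Reactants: 22 thiocarbonyl derivative 18-[(tert-butyldiphenylsilyl)oxy]-3β-[(1H-imidazol-1-ylcarbonothioyl)oxy]labda-8(17),13E-dien-15-yl acetate
Product: 23 silyl ether 18-[(tert-butyldiphenylsilyl)oxy]labda-8(17),13E-dien-15-yl acetate
Conditions: Bu3SnH, AIBN (cat.), toluene, 100 °C
Reagents that add atoms: none
Why: Barton–McCombie deoxygenation should remove the temporary C3 oxygen, since the stannyl radical adds to sulfur, β-scission releases the secondary C3 radical and this abstracts hydrogen from Bu3SnH before it can reach any alkene, with no stereocentre affected because C3 becomes CH2.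

Step 16
Reactants: 23 silyl ether 18-[(tert-butyldiphenylsilyl)oxy]labda-8(17),13E-dien-15-yl acetate
Product: 24 primary alcohol 18-hydroxylabda-8(17),13E-dien-15-yl acetate
Conditions: TBAF, AcOH, THF, rt to 40 °C
Reagents that add atoms: none
Why: Fluoride cleavage of the neopentyl silyl ether should free the C18 alcohol, and buffering with acetic acid keeps the medium non-basic so that the C15 acetate is retained.

Step 17
Reactants: 24 primary alcohol 18-hydroxylabda-8(17),13E-dien-15-yl acetate
Product: 25 aldehyde 18-oxolabda-8(17),13E-dien-15-yl acetate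
Conditions: Dess–Martin periodinane, NaHCO3, CH2Cl2, rt
Reagents that add atoms: none
Why: Dess–Martin oxidation should take the hindered primary alcohol to the aldehyde under buffered, non-acidic conditions that leave both alkenes and the acetate alone; C4 is quaternary and cannot epimerise.

Step 18
Reactants: 25 aldehyde 18-oxolabda-8(17),13E-dien-15-yl acetate
Product: 26 target 15-acetoxylabda-8(17),13E-dien-18-oic acid
Conditions: NaClO2, NaH2PO4, 2-methylbut-2-ene, t-BuOH–H2O, rt
Reagents that add atoms: sodium chlorite, [Na+].[O-]Cl=O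
Why: Pinnick oxidation should convert the neopentyl aldehyde to the carboxylic acid, the hypochlorous acid by-product being trapped by 2-methylbut-2-ene so that the exocyclic and trisubstituted alkenes survive.

**Compound list**

1 | geranyl chloride, (2E)-1-chloro-3,7-dimethylocta-2,6-diene | CC(C)=CCC/C(C)=C/CCl | starting material
2 | (2E,6E)-8-chloro-2,6-dimethylocta-2,6-dien-1-ol | OC/C(C)=C/CC/C(C)=C/CCl | intermediate
3 | tert-butyl{[(2E,6E)-8-chloro-2,6-dimethylocta-2,6-dien-1-yl]oxy}dimethylsilane | CC(C)(C)[Si](C)(C)OC/C(C)=C/CC/C(C)=C/CCl | intermediate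
4 | 1-(trimethylsilyl)prop-1-yne | CC#C[Si](C)(C)C | starting material
5 | 3-lithio-1-(trimethylsilyl)prop-1-yne (formed in the flask) | [Li]CC#C[Si](C)(C)C | intermediate
6 | tert-butyl{[(2E,6E)-2,6-dimethyl-11-(trimethylsilyl)undeca-2,6-dien-10-yn-1-yl]oxy}dimethylsilane (formed in the flask) | CC(C)(C)[Si](C)(C)OC/C(C)=C/CC/C(C)=C/CCC#C[Si](C)(C)C | intermediate
7 | tert-butyl{[(2E,6E)-2,6-dimethylundeca-2,6-dien-10-yn-1-yl]oxy}dimethylsilane | CC(C)(C)[Si](C)(C)OC/C(C)=C/CC/C(C)=C/CCC#C | intermediate
8 | {(1Z,5E,9E)-11-[(tert-butyldimethylsilyl)oxy]-6,10-dimethyl-2-[(trimethylsilyl)methyl]undeca-1,5,9-trien-1-yl}copper (formed in the flask) | CC(C)(C)[Si](C)(C)OC/C(C)=C/CC/C(C)=C/CC/C(C[Si](C)(C)C)=C/[Cu] | intermediate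
9 | tert-butyl{[(2E,6E,10Z)-11-iodo-2,6-dimethyl-10-[(trimethylsilyl)methyl]undeca-2,6,10-trien-1-yl]oxy}dimethylsilane | CC(C)(C)[Si](C)(C)OC/C(C)=C/CC/C(C)=C/CC/C(C[Si](C)(C)C)=C/I | intermediate
10 | tert-butyl(but-3-yn-1-yloxy)dimethylsilane | C#CCCO[Si](C)(C)C(C)(C)C | starting material
11 | {(1E)-4-[(tert-butyldimethylsilyl)oxy]-2-methylbut-1-en-1-yl}dimethylalane (formed in the flask) | C[Al](C)/C=C(\C)CCO[Si](C)(C)C(C)(C)C | intermediate
12 | (2E)-5-[(tert-butyldimethylsilyl)oxy]-3-methylpent-2-en-1-ol | OC/C=C(\C)CCO[Si](C)(C)C(C)(C)C | intermediate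
13 | (2E)-5-[(tert-butyldimethylsilyl)oxy]-3-methylpent-2-en-1-yl acetate | CC(=O)OC/C=C(\C)CCO[Si](C)(C)C(C)(C)C | intermediate
14 | (2E)-5-hydroxy-3-methylpent-2-en-1-yl acetate | CC(=O)OC/C=C(\C)CCO | intermediate
15 | (2E)-5-iodo-3-methylpent-2-en-1-yl acetate | CC(=O)OC/C=C(\C)CCI | intermediate
16 | [(3E)-5-(acetyloxy)-3-methylpent-3-en-1-yl](iodo)zinc (formed in the flask) | CC(=O)OC/C=C(\C)CC[Zn]I | intermediate
17 | (2E,6Z,10E,14E)-16-[(tert-butyldimethylsilyl)oxy]-3,11,15-trimethyl-7-[(trimethylsilyl)methyl]hexadeca-2,6,10,14-tetraen-1-yl acetate | CC(C)(C)[Si](C)(C)OC/C(C)=C/CC/C(C)=C/CC/C(C[Si](C)(C)C)=C/CC/C(C)=C/COC(C)=O | intermediate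
18 | (2E,6Z,10E,14E)-16-hydroxy-3,11,15-trimethyl-7-[(trimethylsilyl)methyl]hexadeca-2,6,10,14-tetraen-1-yl acetate | OC/C(C)=C/CC/C(C)=C/CC/C(C[Si](C)(C)C)=C/CC/C(C)=C/COC(C)=O | intermediate
19 | (2E,6Z,10E)-13-[(2S,3S)-3-(hydroxymethyl)-3-methyloxiran-2-yl]-3,11-dimethyl-7-[(trimethylsilyl)methyl]trideca-2,6,10-trien-1-yl acetate | CC(=O)OC/C=C(\C)CC/C=C(C[Si](C)(C)C)/CC/C=C(\C)CC[C@@H]1O[C@@]1(C)CO | intermediate
20 | (2E,6Z,10E)-13-[(2S,3S)-3-{[(tert-butyldiphenylsilyl)oxy]methyl}-3-methyloxiran-2-yl]-3,11-dimethyl-7-[(trimethylsilyl)methyl]trideca-2,6,10-trien-1-yl acetate | CC(=O)OC/C=C(\C)CC/C=C(C[Si](C)(C)C)/CC/C=C(\C)CC[C@@H]1O[C@@]1(C)CO[Si](c2ccccc2)(c3ccccc3)C(C)(C)C | intermediate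
21 | 18-[(tert-butyldiphenylsilyl)oxy]-3β-hydroxylabda-8(17),13E-dien-15-yl acetate (trans-decalin; 4α-CH2OSi, 4β-CH3, 5α-H, 9α-H, 10β-CH3) | C=C1CC[C@@H]2[C@](C)(CC[C@H](O)[C@@]2(C)CO[Si](c3ccccc3)(c4ccccc4)C(C)(C)C)[C@H]1CC/C(C)=C/COC(C)=O | intermediate
22 | 18-[(tert-butyldiphenylsilyl)oxy]-3β-[(1H-imidazol-1-ylcarbonothioyl)oxy]labda-8(17),13E-dien-15-yl acetate | C=C1CC[C@@H]2[C@](C)(CC[C@H](OC(=S)n3ccnc3)[C@@]2(C)CO[Si](c4ccccc4)(c5ccccc5)C(C)(C)C)[C@H]1CC/C(C)=C/COC(C)=O | intermediate
23 | 18-[(tert-butyldiphenylsilyl)oxy]labda-8(17),13E-dien-15-yl acetate | C=C1CC[C@@H]2[C@](C)(CCC[C@@]2(C)CO[Si](c3ccccc3)(c4ccccc4)C(C)(C)C)[C@H]1CC/C(C)=C/COC(C)=O | intermediate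
24 | 18-hydroxylabda-8(17),13E-dien-15-yl acetate | C=C1CC[C@@H]2[C@](C)(CCC[C@@]2(C)CO)[C@H]1CC/C(C)=C/COC(C)=O | intermediate
25 | 18-oxolabda-8(17),13E-dien-15-yl acetate | C=C1CC[C@@H]2[C@](C)(CCC[C@@]2(C)C=O)[C@H]1CC/C(C)=C/COC(C)=O | intermediate
26 | 15-acetoxylabda-8(17),13E-dien-18-oic acid, (1R,4aR,5S,8aR)-5-[(3E)-5-acetoxy-3-methylpent-3-en-1-yl]-1,4a-dimethyl-6-methylidenedecahydronaphthalene-1-carboxylic acid | C=C1CC[C@@H]2[C@](C)(CCC[C@@]2(C)C(=O)O)[C@H]1CC/C(C)=C/COC(C)=O | target

**Step count and risks**

Total step count: 18. Longest linear sequence: 14 steps (steps 1–4, then 9–18; the branch through steps 5–8 joins at step 9 and is equally long).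

Step 13 is the step most likely to fail. Ionisation of the C4–O bond may outrun π-participation, because the siloxymethyl group retards build-up of positive charge at C4; this would lead to a hydride shift from C3 or to arrest after ring A, and the allylsilane may be protodesilylated before C10 becomes cationic. The fallback moves the same ring closures to the radical manifold. It sets out from 20 and comes back at 21: Cp2TiCl, generated from Cp2TiCl2 and Mn dust in THF (trivalent titanium), should open the epoxide homolytically at the tertiary carbon. The C4 radical should then close ring A and ring B by the same 6-endo additions, and the β-silyl tertiary radical at C8, once trapped by a second titanium centre, should collapse to the 8(17)-alkene with loss of the silyl group. In this manifold C4 is no longer fixed by inversion but by the preference of the large CH2OSi group for the equatorial site. No compound outside the list is made (further compound: none F0).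

Step 4 is the second risk. Addition of the stabilised silylmethylcopper reagent to an alkyl-substituted alkyne may be slower than decay of the reagent or deprotonation of the alkyne, and iodine may attack the newly formed allylsilane during iodinolysis. The fallback installs boron and the silylmethyl group in one copper-catalysed syn-carboboration instead of a stoichiometric carbometalation. It sets out from 7: B2pin2, ICH2SiMe3, CuCl (cat.), Xantphos and NaOt-Bu in THF should place boron on the terminal carbon and the silylmethyl group on the internal carbon, cis to each other, to give 2-{(1Z,5E,9E)-11-[(tert-butyldimethylsilyl)oxy]-6,10-dimethyl-2-[(trimethylsilyl)methyl]undeca-1,5,9-trien-1-yl}-4,4,5,5-tetramethyl-1,3,2-dioxaborolane F1. Iododeboronation with retention (NaOH, I2, THF–H2O, 0 °C) then comes back to the route at 9.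

Step 14 is the third risk. Acylation of the C3 hydroxyl may stall, because it is flanked by quaternary C4 carrying the bulky silyloxymethyl group, so that no substrate for the radical deoxygenation is formed. The fallback removes the oxygen through the carbonyl group instead and bypasses steps 14 and 15. It sets out from 21: Dess–Martin oxidation should give 18-[(tert-butyldiphenylsilyl)oxy]-3-oxolabda-8(17),13E-dien-15-yl acetate F2. Condensation with 4-methylbenzenesulfonohydrazide (EtOH, 60 °C) should give 18-[(tert-butyldiphenylsilyl)oxy]-3-[2-(4-methylbenzenesulfonyl)hydrazinylidene]labda-8(17),13E-dien-15-yl acetate F3. Reduction of this tosylhydrazone with catecholborane (CHCl3, 0 °C), followed by NaOAc·3H2O at reflux, should give the C3 methylene compound and come back to the route at 23, with the acetate and both alkenes untouched.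

**Further compounds**

F0 | step 13 | none | none
F1 | step 4 | 2-{(1Z,5E,9E)-11-[(tert-butyldimethylsilyl)oxy]-6,10-dimethyl-2-[(trimethylsilyl)methyl]undeca-1,5,9-trien-1-yl}-4,4,5,5-tetramethyl-1,3,2-dioxaborolane | CC(C)(C)[Si](C)(C)OC/C(C)=C/CC/C(C)=C/CC/C(C[Si](C)(C)C)=C/B1OC(C)(C)C(C)(C)O1
F2 | step 14 | 18-[(tert-butyldiphenylsilyl)oxy]-3-oxolabda-8(17),13E-dien-15-yl acetate | C=C1CC[C@@H]2[C@](C)(CCC(=O)[C@@]2(C)CO[Si](c3ccccc3)(c4ccccc4)C(C)(C)C)[C@H]1CC/C(C)=C/COC(C)=O
F3 | step 14 | 18-[(tert-butyldiphenylsilyl)oxy]-3-[2-(4-methylbenzenesulfonyl)hydrazinylidene]labda-8(17),13E-dien-15-yl acetate | C=C1CC[C@@H]2[C@](C)(CCC(=NNS(=O)(=O)c3ccc(C)cc3)[C@@]2(C)CO[Si](c4ccccc4)(c5ccccc5)C(C)(C)C)[C@H]1CC/C(C)=C/COC(C)=O
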